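## Retrosynthetic overview

1. Target 25 is a germacranoid: a ten-membered carbocycle (ring A, C1–C10) with a ring-cis (Z) C1=C10 enone (C9=O), a C4–C5 oxirane fused to ring A, a spiro C7–C11 oxirane, and acetates on C12 and C15.
2. Enabling feature: C1=C10 is the only C=C of ring A, it is ring-cis (the low-strain geometry of a cyclodecene) and conjugated to C9=O. Ring A is therefore opened at C1=C10 to the acyclic isopropenyl ketone 24 and closed last by ring-closing metathesis, which gives 25 directly.
3. Both oxiranes are 2,3-epoxy alcohol acetates (C15–C4–C5 and C12–C11–C7), so all four stereocentres are set on the open chain by two reagent-controlled Sharpless epoxidations of the skipped diene 17.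
4. 17 comes from C6–C7 coupling of allylic bromide 7 (C1–C6, C15) with the alkenylmagnesium from iodide 15 (C7–C14). The two olefin geometries come from directed trans-hydroalumination/Negishi coupling and from anti-carbomagnesiation of propargylic alcohols.
5. Order of ring formation: C7–C11 oxirane (step 10), C4–C5 oxirane (step 13), ring A (step 17).

Key step: step 17

Remark: locants follow germacrane numbering (C15 on C4 and C12 on C11 are the acetoxymethyl carbons, C14 on C10 and C13 on C11 the methyl carbons); C9 is introduced racemic in step 5 and carried as both epimers until it is oxidised in step 16, and the CIP label of C7 changes with the C9 substituent although its configuration does not.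

## Route

Step 1
Reactants: 1 but-2-yne-1,4-diol
Product: 2 4-[(4-methoxybenzyl)oxy]but-2-yn-1-ol
Conditions: PMBCl (1 equiv), KOH, 1 (4 equiv), DMSO, rt
Reagents that add atoms: 4-methoxybenzyl chloride, COc1ccc(CCl)cc1
Why: Williamson etherification of the symmetrical diol, used in excess, should give the mono-ether, whose free hydroxyl (on the future C6) is the directing group of step 2.

Step 2
Reactants: 2 4-[(4-methoxybenzyl)oxy]but-2-yn-1-ol
Product: 4 (2Z)-3-iodo-4-[(4-methoxybenzyl)oxy]but-2-en-1-ol, via cyclic alkenylaluminate 3 (not isolated)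
Conditions: NaAlH2(OCH2CH2OMe)2, THF, 0 °C; then I2, −78 → 0 °C; aqueous work-up
Reagents that add atoms: iodine, II
Why: Hydroxyl-directed trans-hydroalumination of the propargylic alcohol delivers hydride to C5 and holds aluminium on C4 cis to C6 in a five-membered alkoxyaluminate, and iodinolysis with retention should give the (Z)-iodide, which fixes C15 trans to C6.

Step 3
Reactants: 4 (2Z)-3-iodo-4-[(4-methoxybenzyl)oxy]but-2-en-1-ol; 5 but-3-en-1-ylzinc bromide
Product: 6 (2E)-3-{[(4-methoxybenzyl)oxy]methyl}hepta-2,6-dien-1-ol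
Conditions: 5 (2.5 equiv), Pd(dppf)Cl2 (5 mol%), THF, 50 °C
Reagents that add atoms: none
Why: Negishi sp2–sp3 cross-coupling replaces iodine by the butenyl chain (C3–C1 plus the carbon later lost as ethene) with retention of olefin geometry, so that C3 is cis and C15 trans to C6.

Step 4
Reactants: 6 (2E)-3-{[(4-methoxybenzyl)oxy]methyl}hepta-2,6-dien-1-ol
Product: 7 (2E)-1-bromo-3-{[(4-methoxybenzyl)oxy]methyl}hepta-2,6-diene
Conditions: CBr4, PPh3, CH2Cl2, 0 °C
Reagents that add atoms: tetrabromomethane, BrC(Br)(Br)Br
Why: Appel bromination of the primary allylic alcohol should proceed by SN2 displacement without allylic transposition or change of olefin geometry.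

Step 5
Reactants: 8 2-methylprop-2-enal; 9 3-bromoprop-1-yne
Product: 10 rac-2-methylhex-1-en-5-yn-3-ol
Conditions: Zn (activated), THF, 0 °C → rt; H2O work-up
Reagents that add atoms: none
Why: Zinc-mediated Barbier propargylation should give the homopropargylic alcohol (the organozinc adds through its γ-carbon), and the new carbinol centre C9 is left racemic on purpose because it becomes the ketone in step 16.

Step 6
Reactants: 10 rac-2-methylhex-1-en-5-yn-3-ol
Product: 11 rac-tert-butyldimethyl[(2-methylhex-1-en-5-yn-3-yl)oxy]silane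
Conditions: TBSCl, imidazole, DMF, rt
Reagents that add atoms: tert-butyldimethylsilyl chloride, CC(C)(C)[Si](C)(C)Cl
Why: Standard silylation protects the secondary allylic alcohol against the organometallic steps that follow.

Step 7
Reactants: 11 rac-tert-butyldimethyl[(2-methylhex-1-en-5-yn-3-yl)oxy]silane
Product: 13 rac-5-[(tert-butyldimethylsilyl)oxy]-6-methylhept-6-en-2-yn-1-ol, via lithium acetylide 12 (not isolated)
Conditions: n-BuLi, THF, −78 °C; then (CH2O)n, −78 °C → rt; H2O
Reagents that add atoms: formaldehyde (as paraformaldehyde), C=O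
Why: Addition of the lithium acetylide to formaldehyde installs C12 as the propargylic alcohol that directs the carbometalation of step 8.

Step 8
Reactants: 13 rac-5-[(tert-butyldimethylsilyl)oxy]-6-methylhept-6-en-2-yn-1-ol
Product: 15 rac-(2Z)-5-[(tert-butyldimethylsilyl)oxy]-3-iodo-2,6-dimethylhepta-2,6-dien-1-ol, via alkenylmagnesium bromide 14 (not isolated)
Conditions: MeMgBr (3 equiv), CuI (10 mol%), THF, 0 → 40 °C; then I2, −30 → 0 °C; H2O
Reagents that add atoms: methylmagnesium bromide, C[Mg]Br; iodine, II
Why: Copper-catalysed anti-carbomagnesiation of the propargylic alkoxide adds the methyl group (C13) to C11 and magnesium to C7, held cis to the CH2O group in a five-membered chelate, and iodinolysis with retention should give the tetrasubstituted (Z)-iodide in which C8 is cis to the methyl group.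

Step 9
Reactants: 15 rac-(2Z)-alkenyl iodide; 7 (2E)-allylic bromide
Product: 17 rac-(2E,5E)-3-{2-[(tert-butyldimethylsilyl)oxy]-3-methylbut-3-en-1-yl}-6-{[(4-methoxybenzyl)oxy]methyl}-2-methyldeca-2,5,9-trien-1-ol, via alkenylmagnesium chloride 16 (not isolated)
Conditions: i-PrMgCl·LiCl (2.1 equiv), THF, −20 → 0 °C; then 7, Li2CuCl4 (5 mol%), −30 → 0 °C; H2O
Reagents that add atoms: none
Why: Alkoxide-assisted iodine–magnesium exchange regenerates the chelated alkenylmagnesium with retention, and the copper-catalysed Grignard coupling with the primary allylic bromide should take place at the CH2Br carbon (SN2, the γ-carbon being fully substituted), forming the C6–C7 bond with both olefin geometries intact.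

Step 10
Reactants: 17 rac-(2E,5E)-trienol
Product: 18 {(2S,3S)-3-{2-[(tert-butyldimethylsilyl)oxy]-3-methylbut-3-en-1-yl}-3-[(2E)-3-{[(4-methoxybenzyl)oxy]methyl}hepta-2,6-dien-1-yl]-2-methyloxiran-2-yl}methanol (both C9 epimers)
Conditions: Ti(OiPr)4 (10 mol%), L-(+)-diethyl tartrate (12 mol%), t-BuOOH, 4 Å molecular sieves, CH2Cl2, −20 °C
Reagents that add atoms: tert-butyl hydroperoxide, CC(C)(C)OO
Why: Sharpless asymmetric epoxidation acts only on the olefin of the free allylic alcohol (C7=C11), L-(+)-tartrate delivers oxygen to the face that makes C11 S, and the olefin geometry (C6 cis to C12) then fixes C7 as in the target.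

Step 11
Reactants: 18 epoxy alcohol
Product: 19 {(2S,3S)-3-{2-[(tert-butyldimethylsilyl)oxy]-3-methylbut-3-en-1-yl}-3-[(2E)-3-{[(4-methoxybenzyl)oxy]methyl}hepta-2,6-dien-1-yl]-2-methyloxiran-2-yl}methyl acetate (both C9 epimers)
Conditions: Ac2O, pyridine, DMAP (cat.), CH2Cl2, 0 °C
Reagents that add atoms: acetic anhydride, CC(=O)OC(C)=O
Why: DMAP-catalysed acylation installs the C12 acetate of the target and removes the free hydroxyl next to the acid-sensitive tetrasubstituted oxirane.

Step 12
Reactants: 19 epoxy acetate
Product: 20 {(2S,3S)-3-{2-[(tert-butyldimethylsilyl)oxy]-3-methylbut-3-en-1-yl}-3-[(2E)-3-(hydroxymethyl)hepta-2,6-dien-1-yl]-2-methyloxiran-2-yl}methyl acetate (both C9 epimers)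
Conditions: DDQ, CH2Cl2/pH 7 buffer, 0 °C
Reagents that add atoms: none
Why: Oxidative cleavage of the 4-methoxybenzyl ether under buffered two-phase conditions should free the C15 allylic alcohol without touching the oxirane, the acetate, the silyl ether or the olefins.

Step 13
Reactants: 20 allylic alcohol
Product: 21 {(2S,3S)-3-{[(2R,3R)-3-(but-3-en-1-yl)-3-(hydroxymethyl)oxiran-2-yl]methyl}-3-{2-[(tert-butyldimethylsilyl)oxy]-3-methylbut-3-en-1-yl}-2-methyloxiran-2-yl}methyl acetate (both C9 epimers)
Conditions: Ti(OiPr)4 (10 mol%), D-(−)-diethyl tartrate (12 mol%), t-BuOOH, 4 Å molecular sieves, CH2Cl2, −20 °C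
Reagents that add atoms: tert-butyl hydroperoxide, CC(C)(C)OO
Why: A second Sharpless asymmetric epoxidation, directed by the C15 hydroxyl and run with D-(−)-tartrate, should set C4 and C5 (both R) under reagent control, the cis relation of C3 and C6 in the olefin being carried into the oxirane.

Step 14
Reactants: 21 bis-epoxy alcohol
Product: 22 {(2S,3S)-3-{[(2R,3R)-3-(acetoxymethyl)-3-(but-3-en-1-yl)oxiran-2-yl]methyl}-3-{2-[(tert-butyldimethylsilyl)oxy]-3-methylbut-3-en-1-yl}-2-methyloxiran-2-yl}methyl acetate (both C9 epimers)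
Conditions: Ac2O, pyridine, DMAP (cat.), CH2Cl2, 0 °C
Reagents that add atoms: acetic anhydride, CC(=O)OC(C)=O
Why: Acylation of the primary epoxy alcohol installs the C15 acetate of the target.

Step 15
Reactants: 22 bis-epoxy diacetate silyl ether
Product: 23 {(2S,3R)-3-{[(2R,3R)-3-(acetoxymethyl)-3-(but-3-en-1-yl)oxiran-2-yl]methyl}-3-(2-hydroxy-3-methylbut-3-en-1-yl)-2-methyloxiran-2-yl}methyl acetate (both C9 epimers)
Conditions: TBAF, AcOH (1:1), THF, rt
Reagents that add atoms: none
Why: Fluoride cleaves the secondary silyl ether, and the acetic acid buffer keeps the medium from becoming basic enough for acetate migration or oxirane opening.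

Step 16
Reactants: 23 bis-epoxy diacetate carbinol
Product: 24 {(2S,3S)-3-{[(2R,3R)-3-(acetoxymethyl)-3-(but-3-en-1-yl)oxiran-2-yl]methyl}-2-methyl-3-(3-methyl-2-oxobut-3-en-1-yl)oxiran-2-yl}methyl acetate
Conditions: Dess–Martin periodinane, pyridine, CH2Cl2, 0 °C
Reagents that add atoms: none
Why: Dess–Martin oxidation of the allylic alcohol under pyridine buffer should give the isopropenyl ketone, which merges the two C9 epimers into one compound without exposing the base-sensitive β,γ-epoxy ketone to strong base.

Step 17
Reactants: 24 acyclic isopropenyl ketone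
Product: 25 (1(10)Z,4R,5R,7S,11S)-4,5:7,11-diepoxy-9-oxogermacr-1(10)-ene-12,15-diyl diacetate (CNP0185847.4)
Conditions: second-generation Grubbs catalyst (H2IMes)(PCy3)Cl2Ru=CHPh (10 mol%), toluene (1 mM), 80 °C, argon sparge
Reagents that add atoms: none
Why: The ruthenium alkylidene loads onto the unhindered monosubstituted C1=CH2 olefin, the C1 alkylidene then adds across the 1,1-disubstituted C10=CH2 olefin of the isopropenyl ketone through a ruthenacyclobutane, and cycloreversion expels ethene, whose removal drives the closure. The closest known reaction type is ring-closing metathesis to medium-ring (nine- to eleven-membered) carbocycles and to cyclic 2-methyl enones and enoates from methacryloyl-type olefins. One ring is closed, the ten-membered carbocycle (ring A), by formation of the endocyclic C1=C10 double bond between the two chain termini; both oxiranes are already in place and are inert. No stereocentre is formed; the only stereochemical element is the olefin geometry, and the ring-cis (Z) isomer should prevail because a trans trisubstituted double bond is considerably more strained than a cis one in a cyclodecene, as is the metallacycle that leads to it. The step needs ring closure to beat oligomerisation and needs chemoselectivity: high dilution, the presence of only two olefins (of which only the terminal one can homodimerise, and reversibly) and the two turn elements built into the chain (the cis-substituted C4–C5 oxirane and the fully substituted spiro carbon C7) should secure the first, and the tolerance of the catalyst toward oxiranes, esters and ketones the second.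

## Compound list

1 | but-2-yne-1,4-diol | OCC#CCO | starting material
2 | 4-[(4-methoxybenzyl)oxy]but-2-yn-1-ol | OCC#CCOCc1ccc(OC)cc1 | intermediate
3 | sodium cyclic alkenylaluminate from 2 (five-membered O–Al–C4=C5–C6 ring, two 2-methoxyethoxy groups on aluminium; not isolated) | [Na+].COCCO[Al-]1(OCCOC)OCC=C1COCc2ccc(OC)cc2 | intermediate
4 | (2Z)-3-iodo-4-[(4-methoxybenzyl)oxy]but-2-en-1-ol | OC/C=C(\I)COCc1ccc(OC)cc1 | intermediate
5 | but-3-en-1-ylzinc bromide (commercial THF solution) | C=CCC[Zn]Br | starting material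
6 | (2E)-3-{[(4-methoxybenzyl)oxy]methyl}hepta-2,6-dien-1-ol | OC/C=C(\CCC=C)COCc1ccc(OC)cc1 | intermediate
7 | (2E)-1-bromo-3-{[(4-methoxybenzyl)oxy]methyl}hepta-2,6-diene | BrC/C=C(\CCC=C)COCc1ccc(OC)cc1 | intermediate
8 | 2-methylprop-2-enal (methacrolein) | CC(=C)C=O | starting material
9 | 3-bromoprop-1-yne (propargyl bromide) | C#CCBr | starting material
10 | rac-2-methylhex-1-en-5-yn-3-ol | C=C(C)C(O)CC#C | intermediate
11 | rac-tert-butyldimethyl[(2-methylhex-1-en-5-yn-3-yl)oxy]silane | C=C(C)C(CC#C)O[Si](C)(C)C(C)(C)C | intermediate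
12 | lithium acetylide of 11 (not isolated) | [Li]C#CCC(O[Si](C)(C)C(C)(C)C)C(C)=C | intermediate
13 | rac-5-[(tert-butyldimethylsilyl)oxy]-6-methylhept-6-en-2-yn-1-ol | OCC#CCC(O[Si](C)(C)C(C)(C)C)C(C)=C | intermediate
14 | alkenylmagnesium bromide from 13 (C7–Mg cis to the CH2O–Mg group; not isolated) | Br[Mg]OC/C(C)=C(\[Mg]Br)CC(O[Si](C)(C)C(C)(C)C)C(C)=C | intermediate
15 | rac-(2Z)-5-[(tert-butyldimethylsilyl)oxy]-3-iodo-2,6-dimethylhepta-2,6-dien-1-ol | OC/C(C)=C(\I)CC(O[Si](C)(C)C(C)(C)C)C(C)=C | intermediate
16 | alkenylmagnesium chloride from 15 (C7–Mg cis to the CH2O–Mg group; not isolated) | Cl[Mg]OC/C(C)=C(\[Mg]Cl)CC(O[Si](C)(C)C(C)(C)C)C(C)=C | intermediate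
17 | rac-(2E,5E)-3-{2-[(tert-butyldimethylsilyl)oxy]-3-methylbut-3-en-1-yl}-6-{[(4-methoxybenzyl)oxy]methyl}-2-methyldeca-2,5,9-trien-1-ol | OC/C(C)=C(/CC(O[Si](C)(C)C(C)(C)C)C(C)=C)C/C=C(\CCC=C)COCc1ccc(OC)cc1 | intermediate
18 | {(2S,3S)-3-{2-[(tert-butyldimethylsilyl)oxy]-3-methylbut-3-en-1-yl}-3-[(2E)-3-{[(4-methoxybenzyl)oxy]methyl}hepta-2,6-dien-1-yl]-2-methyloxiran-2-yl}methanol (both C9 epimers) | OC[C@]1(C)O[C@]1(CC(O[Si](C)(C)C(C)(C)C)C(C)=C)C/C=C(\CCC=C)COCc2ccc(OC)cc2 | intermediate
19 | {(2S,3S)-3-{2-[(tert-butyldimethylsilyl)oxy]-3-methylbut-3-en-1-yl}-3-[(2E)-3-{[(4-methoxybenzyl)oxy]methyl}hepta-2,6-dien-1-yl]-2-methyloxiran-2-yl}methyl acetate (both C9 epimers) | CC(=O)OC[C@]1(C)O[C@]1(CC(O[Si](C)(C)C(C)(C)C)C(C)=C)C/C=C(\CCC=C)COCc2ccc(OC)cc2 | intermediate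
20 | {(2S,3S)-3-{2-[(tert-butyldimethylsilyl)oxy]-3-methylbut-3-en-1-yl}-3-[(2E)-3-(hydroxymethyl)hepta-2,6-dien-1-yl]-2-methyloxiran-2-yl}methyl acetate (both C9 epimers) | CC(=O)OC[C@]1(C)O[C@]1(CC(O[Si](C)(C)C(C)(C)C)C(C)=C)C/C=C(\CCC=C)CO | intermediate
21 | {(2S,3S)-3-{[(2R,3R)-3-(but-3-en-1-yl)-3-(hydroxymethyl)oxiran-2-yl]methyl}-3-{2-[(tert-butyldimethylsilyl)oxy]-3-methylbut-3-en-1-yl}-2-methyloxiran-2-yl}methyl acetate (both C9 epimers) | CC(=O)OC[C@]1(C)O[C@]1(CC(O[Si](C)(C)C(C)(C)C)C(C)=C)C[C@H]2O[C@]2(CCC=C)CO | intermediate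
22 | {(2S,3S)-3-{[(2R,3R)-3-(acetoxymethyl)-3-(but-3-en-1-yl)oxiran-2-yl]methyl}-3-{2-[(tert-butyldimethylsilyl)oxy]-3-methylbut-3-en-1-yl}-2-methyloxiran-2-yl}methyl acetate (both C9 epimers) | CC(=O)OC[C@]1(C)O[C@]1(CC(O[Si](C)(C)C(C)(C)C)C(C)=C)C[C@H]2O[C@]2(CCC=C)COC(C)=O | intermediate
23 | {(2S,3R)-3-{[(2R,3R)-3-(acetoxymethyl)-3-(but-3-en-1-yl)oxiran-2-yl]methyl}-3-(2-hydroxy-3-methylbut-3-en-1-yl)-2-methyloxiran-2-yl}methyl acetate (both C9 epimers) | CC(=O)OC[C@]1(C)O[C@]1(CC(O)C(C)=C)C[C@H]2O[C@]2(CCC=C)COC(C)=O | intermediate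
24 | {(2S,3S)-3-{[(2R,3R)-3-(acetoxymethyl)-3-(but-3-en-1-yl)oxiran-2-yl]methyl}-2-methyl-3-(3-methyl-2-oxobut-3-en-1-yl)oxiran-2-yl}methyl acetate | CC(=O)OC[C@]1(C)O[C@]1(CC(=O)C(C)=C)C[C@H]2O[C@]2(CCC=C)COC(C)=O | intermediate
25 | (1(10)Z,4R,5R,7S,11S)-4,5:7,11-diepoxy-9-oxogermacr-1(10)-ene-12,15-diyl diacetate (CNP0185847.4) | CC(=O)OC[C@]12CC/C=C(/C)C(=O)C[C@]3(C[C@H]1O2)O[C@@]3(C)COC(C)=O | target

## Step count and risks

Total step count: 17. Longest linear sequence: 13 steps (steps 1–4 or steps 5–8, then steps 9–17).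

The three steps most likely to fail:

Step 17 (ring-closing metathesis). Intermolecular metathesis (oligomerisation) may outrun closure of the strained ten-membered ring, the electron-poor 1,1-disubstituted enone olefin may fail to enter the catalytic cycle, or the ring-trans olefin may form alongside the Z isomer. The fallback closes the ring before the ketone exists, on a different substrate class and with a re-ordered end game. It sets out from carbinol 23. Ring-closing metathesis of this diene carbinol (an electron-richer olefin with a free allylic hydroxyl and an sp3 C9) should give the macrocyclic allylic alcohol (1(10)Z)-4,5:7,11-diepoxy-9-hydroxygermacr-1(10)-ene-12,15-diyl diacetate F1 as both C9 epimers. Dess–Martin oxidation of F1 (pyridine, CH2Cl2) comes back to the route at 25.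

Step 9 (alkenyl–allyl coupling). Iodine–magnesium exchange at the hindered tetrasubstituted iodide may be slow, and the copper-catalysed substitution may leak to the γ-carbon of the allylic bromide or scramble an olefin geometry. The fallback replaces the copper-catalysed Grignard allylation by a palladium-catalysed Stille coupling. It sets out from alkynol 13. Carbomagnesiation as in step 8, quenched with Bu3SnCl instead of iodine, should give the alkenylstannane (2Z)-5-[(tert-butyldimethylsilyl)oxy]-2,6-dimethyl-3-(tributylstannyl)hepta-2,6-dien-1-ol F2. Coupling of F2 with bromide 7 (Pd2(dba)3, AsPh3, CuI, DMF) comes back to the route at 17.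

Step 10 (first asymmetric epoxidation). Enantiofacial discrimination may be poor for the tetrasubstituted olefin, or the titanium alkoxide may open or rearrange the tetrasubstituted epoxy alcohol before it is isolated. The fallback leaves the titanium–tartrate system for a different catalyst family that works without a strong Lewis acid. It sets out from 17. Vanadium-catalysed asymmetric epoxidation with a C2-symmetric chiral bishydroxamic acid ligand (VO(OiPr)3, aqueous t-BuOOH, toluene, 0 °C) should give the same epoxy alcohol and comes back to the route at 18 without a new compound.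

Further compounds

F1 | step 17 | (1(10)Z)-4,5:7,11-diepoxy-9-hydroxygermacr-1(10)-ene-12,15-diyl diacetate (oxirane configurations as in 25, both C9 epimers) | CC(=O)OC[C@]12CC/C=C(/C)C(O)C[C@]3(C[C@H]1O2)O[C@@]3(C)COC(C)=O
F2 | step 9 | rac-(2Z)-5-[(tert-butyldimethylsilyl)oxy]-2,6-dimethyl-3-(tributylstannyl)hepta-2,6-dien-1-ol | OC/C(C)=C(\[Sn](CCCC)(CCCC)CCCC)CC(O[Si](C)(C)C(C)(C)C)C(C)=C
F0 | step 10 | none | none
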